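**Plan**

1. Labels used in all names: C1 ketone carbon; C2=C3(CH3) its alkene; C4 and C11 the cyclobutane CH atoms bonded to C3 and C1; C5 the cyclobutane CH bonded to C6(CH3)2; C7 isovalerate carbinol; C8 CH2; C9 tiglate carbinol; C10 the quaternary cyclobutane carbon carrying CH3. Ring A is the cyclobutane C4–C5–C11–C10, ring B the seven-membered ring through C6–C9, ring C the cyclohexenone through C1–C3.
2. Retrosynthesis: cut the two ester C–O bonds (tiglate on O9; isovalerate on O7 together with C9–H), then C7–O (conjugate borylation of a cycloheptenone), then the alkenes C2=C3 and C7=C8 (two ring-closing metatheses), then the ring A bond C10–C11 (Wolff contraction of a diazocyclopentanone), then C10–C9, C4–C3 and C5–C6 back to (R)-4-silyloxycyclopentenone.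
3. Forward: a cyclopentanone is built by three anti additions and contracted to ring A; ring B is closed between C5 and C10, then ring C between C11 and C4; oxygenation of C7 and C9 and the two acylations finish the synthesis.
4. Enabling feature: on ring A the four exocyclic carbons alternate faces (C3 on C4 up, C6 on C5 down, C1 on C11 up, C9 on C10 down), so every neighbouring pair is trans. Three of these relationships come from anti additions around a five-membered ketone, and the fourth (C11) is the thermodynamic one for an ester. A diazo ketone contraction with migration of C10 carries the first three over unchanged.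
5. Stereochemistry: C5 from the silyloxy center of the starting enone; C4 anti to C5; C10 anti to C4; C11 by base equilibration; C7 by a chiral copper catalyst; C9 by intramolecular hydride delivery from the side of O7; the tiglate geometry is purchased.

Key step: step 7

Remark on the chemistry (assumption): the carbinol carbon C9 made in step 4 is expected as a mixture of epimers. It is drawn without configuration in compounds 11–23 and is removed by oxidation in step 13.

**Route**

Step 1
Reactants: 1 (R)-4-(tert-butyldimethylsilyloxy)cyclopent-2-en-1-one; 2 trimethyl(3-methylbut-2-en-1-yl)silane (prenyltrimethylsilane)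
Product: 4 (4R)-4-(2-methylbut-3-en-2-yl)cyclopent-2-en-1-one, via silyloxy ketone 3 (not isolated)
Conditions: TiCl4, CH2Cl2, −78 °C; aq. NaHCO3; then DBU, CH2Cl2, 0 °C to rt
Reagents that add atoms: none
Why: Hosomi–Sakurai conjugate allylation, in which the γ-carbon of the prenylsilane attacks the activated enone at C5 on the face anti to the silyloxy group, creating quaternary C6 with its vinyl group (C7) and setting C5 from the stereocenter of 1; E1cB loss of silanol with DBU then places the alkene at C10=C4.

Step 2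
Reactants: 4 (4R)-4-(2-methylbut-3-en-2-yl)cyclopent-2-en-1-one
Product: 5 (4R)-2-iodo-4-(2-methylbut-3-en-2-yl)cyclopent-2-en-1-one
Conditions: I2, pyridine, CH2Cl2, 0 °C to rt
Reagents that add atoms: iodine, II
Why: pyridine-mediated α-iodination of an enone (amine addition, iodination of the enolate, elimination), which does not involve the C5 stereocenter.

Step 3
Reactants: 5 (4R)-2-iodo-4-(2-methylbut-3-en-2-yl)cyclopent-2-en-1-one
Product: 6 (4R)-2-methyl-4-(2-methylbut-3-en-2-yl)cyclopent-2-en-1-one
Conditions: Me4Sn, Pd2(dba)3 (cat.), AsPh3, CuI (cat.), NMP, 60 °C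
Reagents that add atoms: tetramethylstannane, C[Sn](C)(C)C
Why: Stille coupling of a 2-iodoenone under neutral conditions, the standard way to a 2-methylenone, which should spare the base-sensitive C5 center and the vinyl group.

Step 4
Reactants: 6 (4R)-2-methyl-4-(2-methylbut-3-en-2-yl)cyclopent-2-en-1-one; 7 isopropenylmagnesium bromide; 8 acrolein
Product: 11 (2S,3R,4R)-2-(1-hydroxyprop-2-en-1-yl)-2-methyl-4-(2-methylbut-3-en-2-yl)-3-(prop-1-en-2-yl)cyclopentan-1-one, via silyl enol ether 9 (not isolated), via lithium enolate 10 (not isolated)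
Conditions: 7, CuBr·SMe2 (cat.), TMSCl, THF, −78 to −40 °C; Et3N, pentane, filter; MeLi, THF, 0 °C; 8, −78 °C; AcOH quench at −78 °C
Reagents that add atoms: chlorotrimethylsilane, C[Si](C)(C)Cl (silicon in 9 only); methyllithium, [Li]C (lithium in 10 only)
Why: copper-catalysed 1,4-addition with silyl trapping puts the isopropenyl group on C4 anti to the bulky C5 substituent, and the regiodefined lithium enolate then undergoes aldol 1,2-addition to acrolein on the face anti to that new group, fixing quaternary C10 with its methyl cis and its C9 arm trans to isopropenyl.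

Step 5
Reactants: 11 (2S,3R,4R)-2-(1-hydroxyprop-2-en-1-yl)-2-methyl-4-(2-methylbut-3-en-2-yl)-3-(prop-1-en-2-yl)cyclopentan-1-one
Product: 12 (2S,3R,4R)-2-[1-(tert-butyldimethylsilyloxy)prop-2-en-1-yl]-2-methyl-4-(2-methylbut-3-en-2-yl)-3-(prop-1-en-2-yl)cyclopentan-1-one
Conditions: TBSOTf, 2,6-lutidine, CH2Cl2, −78 °C
Reagents that add atoms: tert-butyldimethylsilyl trifluoromethanesulfonate, CC(C)(C)[Si](C)(C)OS(=O)(=O)C(F)(F)F
Why: silylation of a hindered secondary alcohol with a silyl triflate, which blocks retro-aldol cleavage in the basic steps that follow.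

Step 6
Reactants: 12 (2S,3R,4R)-2-[1-(tert-butyldimethylsilyloxy)prop-2-en-1-yl]-2-methyl-4-(2-methylbut-3-en-2-yl)-3-(prop-1-en-2-yl)cyclopentan-1-one
Product: 14 (2S,3R,4R)-5-diazo-2-[1-(tert-butyldimethylsilyloxy)prop-2-en-1-yl]-2-methyl-4-(2-methylbut-3-en-2-yl)-3-(prop-1-en-2-yl)cyclopentan-1-one, via trifluoroacetyl ketone 13 (not isolated)
Conditions: LiHMDS, THF, −78 °C; CF3CO2CH2CF3; aq. HCl work-up; then MsN3, Et3N, H2O, MeCN, rt
Reagents that add atoms: 2,2,2-trifluoroethyl trifluoroacetate, FC(F)(F)COC(=O)C(F)(F)F (in 13 only); methanesulfonyl azide, CS(=O)(=O)N=[N+]=[N-]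
Why: detrifluoroacetylative diazo transfer (a Regitz-type reaction), which can only place N2 on C11 because C10 is quaternary and C11 is the single enolisable position.

Step 7
Reactants: 14 (2S,3R,4R)-5-diazo-2-[1-(tert-butyldimethylsilyloxy)prop-2-en-1-yl]-2-methyl-4-(2-methylbut-3-en-2-yl)-3-(prop-1-en-2-yl)cyclopentan-1-one
Product: 17 methyl (1R,2R,3R,4S)-2-[1-(tert-butyldimethylsilyloxy)prop-2-en-1-yl]-2-methyl-4-(2-methylbut-3-en-2-yl)-3-(prop-1-en-2-yl)cyclobutane-1-carboxylate, via ketene 15 (not isolated), via C11-epimeric ester 16 (not isolated)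
Conditions: hν (Pyrex-filtered Hg lamp or 365 nm LEDs), MeOH, 0 °C to rt; then NaOMe, MeOH, 40 °C
Reagents that add atoms: methanol, CO
Why: Excitation of the cyclic, cisoid diazo ketone expels N2 and C10 shifts from the carbonyl carbon C1 to C11 with retention, giving cyclobutylidene ketene 15, which methanol intercepts as the ester; this is the photochemical Wolff ring contraction of 2-diazocycloalkanones, an established route from five-membered ketones to cyclobutane esters. Ring A closes by a 1,2-alkyl shift (ring contraction, new bond C10–C11) and not by a cyclisation, so the C4, C5 and C10 centers set on the cyclopentanone are carried over unchanged. The one new center, C11, arises by protonation of the ketene–methanol adduct and is then equilibrated with methoxide, so that the ester should settle trans to the tert-alkyl group on C5 and to the larger arm on C10, completing the up–down–up–down array. The step needs rearrangement to outrun O–H insertion into methanol and carbene addition to the three alkenes; the cisoid geometry enforced by the ring favours concerted migration, no alkene is tethered within reach of C11, and only C10 can migrate because the other carbonyl substituent is the diazo carbon itself.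

Step 8
Reactants: 17 methyl (1R,2R,3R,4S)-2-[1-(tert-butyldimethylsilyloxy)prop-2-en-1-yl]-2-methyl-4-(2-methylbut-3-en-2-yl)-3-(prop-1-en-2-yl)cyclobutane-1-carboxylate
Product: 18 (1R,2R,3R,4S)-2-[1-(tert-butyldimethylsilyloxy)prop-2-en-1-yl]-N-methoxy-N,2-dimethyl-4-(2-methylbut-3-en-2-yl)-3-(prop-1-en-2-yl)cyclobutane-1-carboxamide
Conditions: MeNHOMe·HCl, iPrMgCl, THF, −20 to 0 °C
Reagents that add atoms: N,O-dimethylhydroxylamine hydrochloride, CNOC.Cl
Why: Weinreb amide formation from an ester with the chloromagnesium amide; C11 already has its thermodynamic configuration, so the basic reagent should not erode it.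

Step 9
Reactants: 18 (1R,2R,3R,4S)-2-[1-(tert-butyldimethylsilyloxy)prop-2-en-1-yl]-N-methoxy-N,2-dimethyl-4-(2-methylbut-3-en-2-yl)-3-(prop-1-en-2-yl)cyclobutane-1-carboxamide
Product: 19 rings A/B Weinreb amide (bicyclo[4.1.1]oct-3-ene: C5 and C10 bridged by C6(CH3)2–C7H=C8H–C9H(OTBS); amide on C11 and isopropenyl on C4 on the face opposite the bridge)
Conditions: second-generation Hoveyda–Grubbs catalyst (cat.), toluene (2 mM), 80 °C
Reagents that add atoms: none
Why: ring-closing metathesis of the two monosubstituted alkenes closes cycloheptene ring B (C7=C8) across the cis-1,3 positions C5 and C10; the isopropenyl group cannot reach either partner without a trans-fused small ring, and closing this ring first forces only the two flat top substituents, not the branched bottom ones, into the 1,3-diaxial arrangement.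

Step 10
Reactants: 19 rings A/B Weinreb amide; 20 vinylmagnesium bromide
Product: 21 rings A/B vinyl ketone (as 19, with C11 bearing C(=O)CH=CH2)
Conditions: 20, THF, −20 to 0 °C; cold 1 M HCl quench
Reagents that add atoms: none
Why: Grignard addition to a Weinreb amide stops at the chelated tetrahedral adduct and releases the enone on acidic quench; the only other functions are alkenes and a silyl ether.

Step 11
Reactants: 21 rings A/B vinyl ketone
Product: 22 tricyclic enone silyl ether (rings A, B and C; C1 ketone, C2=C3, C7=C8, C9–OTBS)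
Conditions: second-generation Hoveyda–Grubbs catalyst (cat.), toluene, 80 °C
Reagents that add atoms: none
Why: ring-closing metathesis between the acryloyl and isopropenyl groups, which ring B holds 1,3-diaxial on the same face, forms the trisubstituted enone C2=C3 of ring C.

Step 12
Reactants: 22 tricyclic enone silyl ether
Product: 23 tricyclic enone allylic alcohol (C9–OH, C7=C8)
Conditions: TBAF, THF, rt; aq. NH4Cl
Reagents that add atoms: none
Why: fluoride cleavage of a secondary silyl ether, to which both alkenes and the enone are inert.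

Step 13
Reactants: 23 tricyclic enone allylic alcohol
Product: 24 tricyclic bis-enone (C1 and C9 ketones, C2=C3 and C7=C8)
Conditions: Dess–Martin periodinane, NaHCO3, CH2Cl2, rt
Reagents that add atoms: none
Why: Dess–Martin oxidation of the allylic alcohol removes the uncontrolled C9 center and supplies the cycloheptenone needed to oxygenate C7.

Step 14
Reactants: 24 tricyclic bis-enone
Product: 26 (7R)-ketol (C7–OH on the side of C4, C9 ketone, ring C enone intact), via pinacol boronate 25 (not isolated)
Conditions: B2pin2, CuCl (cat.), NaOtBu (cat.), (R)-1-[(S)-2-(diphenylphosphino)ferrocenyl]ethyldicyclohexylphosphine or its mirror image (cat.), MeOH, THF, 0 °C to rt; then NaBO3·4H2O, THF/H2O, rt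
Reagents that add atoms: bis(pinacolato)diboron, CC1(C)OB(OC1(C)C)B1OC(C)(C)C(C)(C)O1 (in 25 only); sodium perborate, [Na+].[Na+].O[B-]1(O)OO[B-](O)(O)OO1
Why: copper-catalysed asymmetric conjugate borylation followed by stereoretentive perborate oxidation; the ring B enone lies close to a local mirror plane through C5, C8 and C10, so little substrate bias is expected and the ligand antipode that places boron on C7 on the side of C4 is used, while the β,β-disubstituted ring C enone should be inert to phosphine–copper boryl species.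

Step 15
Reactants: 26 (7R)-ketol; 27 3-methylbutanal
Product: 28 (7R,9R)-C7 isovalerate C9 alcohol (trans-1,3; ring C enone intact)
Conditions: SmI2 (0.3 equiv), 27, THF, −10 °C
Reagents that add atoms: none
Why: Evans–Tishchenko reaction, in which the samarium-bound hemiacetal of the C7 hydroxyl delivers hydride to C9 from the side of O7, so O9 should end trans to O7 and the isovalerate ends on O7.

Step 16
Reactants: 28 (7R,9R)-C7 isovalerate C9 alcohol; 29 tiglic acid
Product: 31 target CNP0194415.1 (C9 tiglate, C7 isovalerate of the tricyclic enone), via mixed anhydride 30 (not isolated)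
Conditions: 29, 2,4,6-trichlorobenzoyl chloride, Et3N, THF, rt; then 28, DMAP, toluene, 60 °C
Reagents that add atoms: 2,4,6-trichlorobenzoyl chloride, O=C(Cl)c1c(Cl)cc(Cl)cc1Cl (in 30 only)
Why: Yamaguchi esterification, suited to a hindered secondary alcohol, installs the (E)-2-methylbut-2-enoate without touching the existing ester or the enone.

**Compound list**

1 | (R)-4-(tert-butyldimethylsilyloxy)cyclopent-2-en-1-one | O=C1C=C[C@H](O[Si](C)(C)C(C)(C)C)C1 | starting material
2 | trimethyl(3-methylbut-2-en-1-yl)silane | CC(C)=CC[Si](C)(C)C | starting material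
3 | (3S,4R)-4-(tert-butyldimethylsilyloxy)-3-(2-methylbut-3-en-2-yl)cyclopentan-1-one | O=C1C[C@@H](C(C)(C)C=C)[C@H](O[Si](C)(C)C(C)(C)C)C1 | intermediate
4 | (4R)-4-(2-methylbut-3-en-2-yl)cyclopent-2-en-1-one | O=C1C=C[C@H](C(C)(C)C=C)C1 | intermediate
5 | (4R)-2-iodo-4-(2-methylbut-3-en-2-yl)cyclopent-2-en-1-one | O=C1C(I)=C[C@H](C(C)(C)C=C)C1 | intermediate
6 | (4R)-2-methyl-4-(2-methylbut-3-en-2-yl)cyclopent-2-en-1-one | O=C1C(C)=C[C@H](C(C)(C)C=C)C1 | intermediate
7 | isopropenylmagnesium bromide | CC(=C)[Mg]Br | starting material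
8 | acrolein | C=CC=O | starting material
9 | trimethyl{[(3R,4R)-2-methyl-4-(2-methylbut-3-en-2-yl)-3-(prop-1-en-2-yl)cyclopent-1-en-1-yl]oxy}silane | C[Si](C)(C)OC1=C(C)[C@@H](C(C)=C)[C@H](C(C)(C)C=C)C1 | intermediate
10 | lithium (3R,4R)-2-methyl-4-(2-methylbut-3-en-2-yl)-3-(prop-1-en-2-yl)cyclopent-1-en-1-olate | [Li]OC1=C(C)[C@@H](C(C)=C)[C@H](C(C)(C)C=C)C1 | intermediate
11 | (2S,3R,4R)-2-(1-hydroxyprop-2-en-1-yl)-2-methyl-4-(2-methylbut-3-en-2-yl)-3-(prop-1-en-2-yl)cyclopentan-1-one (C9 epimers) | O=C1C[C@@H](C(C)(C)C=C)[C@H](C(C)=C)[C@@]1(C)C(O)C=C | intermediate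
12 | (2S,3R,4R)-2-[1-(tert-butyldimethylsilyloxy)prop-2-en-1-yl]-2-methyl-4-(2-methylbut-3-en-2-yl)-3-(prop-1-en-2-yl)cyclopentan-1-one | O=C1C[C@@H](C(C)(C)C=C)[C@H](C(C)=C)[C@@]1(C)C(O[Si](C)(C)C(C)(C)C)C=C | intermediate
13 | 5-(trifluoroacetyl) derivative of 12 (at C11) | O=C1C(C(=O)C(F)(F)F)[C@@H](C(C)(C)C=C)[C@H](C(C)=C)[C@@]1(C)C(O[Si](C)(C)C(C)(C)C)C=C | intermediate
14 | (2S,3R,4R)-5-diazo-2-[1-(tert-butyldimethylsilyloxy)prop-2-en-1-yl]-2-methyl-4-(2-methylbut-3-en-2-yl)-3-(prop-1-en-2-yl)cyclopentan-1-one | O=C1C(=[N+]=[N-])[C@@H](C(C)(C)C=C)[C@H](C(C)=C)[C@@]1(C)C(O[Si](C)(C)C(C)(C)C)C=C | intermediate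
15 | cyclobutylidene ketene (C11=C1=O; C5, C4, C10 substituted as in 17) | O=C=C1[C@@H](C(C)(C)C=C)[C@H](C(C)=C)[C@@]1(C)C(O[Si](C)(C)C(C)(C)C)C=C | intermediate
16 | methyl (1S,2R,3R,4S) ester, the C11 epimer of 17 (ester cis to the C6 arm) | COC(=O)[C@H]1[C@@H](C(C)(C)C=C)[C@H](C(C)=C)[C@@]1(C)C(O[Si](C)(C)C(C)(C)C)C=C | intermediate
17 | methyl (1R,2R,3R,4S)-2-[1-(tert-butyldimethylsilyloxy)prop-2-en-1-yl]-2-methyl-4-(2-methylbut-3-en-2-yl)-3-(prop-1-en-2-yl)cyclobutane-1-carboxylate | COC(=O)[C@@H]1[C@@H](C(C)(C)C=C)[C@H](C(C)=C)[C@@]1(C)C(O[Si](C)(C)C(C)(C)C)C=C | intermediate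
18 | (1R,2R,3R,4S)-2-[1-(tert-butyldimethylsilyloxy)prop-2-en-1-yl]-N-methoxy-N,2-dimethyl-4-(2-methylbut-3-en-2-yl)-3-(prop-1-en-2-yl)cyclobutane-1-carboxamide | CON(C)C(=O)[C@@H]1[C@@H](C(C)(C)C=C)[C@H](C(C)=C)[C@@]1(C)C(O[Si](C)(C)C(C)(C)C)C=C | intermediate
19 | rings A/B Weinreb amide (bicyclo[4.1.1]oct-3-ene; bridge C6(CH3)2–C7H=C8H–C9H(OTBS) between C5 and C10; amide on C11 and isopropenyl on C4 anti to the bridge) | CON(C)C(=O)[C@@H]1[C@@H]2[C@H](C(C)=C)[C@@]1(C)C(O[Si](C)(C)C(C)(C)C)C=CC2(C)C | intermediate
20 | vinylmagnesium bromide | C=C[Mg]Br | starting material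
21 | rings A/B vinyl ketone (as 19 with C(=O)CH=CH2 on C11) | C=CC(=O)[C@@H]1[C@@H]2[C@H](C(C)=C)[C@@]1(C)C(O[Si](C)(C)C(C)(C)C)C=CC2(C)C | intermediate
22 | tricyclic enone silyl ether (C1 ketone, C2=C3, C7=C8, C9–OTBS) | CC(C)(C)[Si](C)(C)OC1C=CC(C)(C)[C@@H]2[C@H]3C(=O)C=C(C)[C@@H]2[C@]31C | intermediate
23 | tricyclic enone allylic alcohol (C9–OH) | OC1C=CC(C)(C)[C@@H]2[C@H]3C(=O)C=C(C)[C@@H]2[C@]31C | intermediate
24 | tricyclic bis-enone (C1 and C9 ketones) | O=C1C=CC(C)(C)[C@@H]2[C@H]3C(=O)C=C(C)[C@@H]2[C@]31C | intermediate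
25 | C7 pinacol boronate of the C9 ketone (boron on the side of C4) | O=C1C[C@@H](B2OC(C)(C)C(C)(C)O2)C(C)(C)[C@@H]3[C@H]4C(=O)C=C(C)[C@@H]3[C@]41C | intermediate
26 | (7R)-ketol (C7–OH, C9 ketone) | O=C1C[C@@H](O)C(C)(C)[C@@H]2[C@H]3C(=O)C=C(C)[C@@H]2[C@]31C | intermediate
27 | 3-methylbutanal | CC(C)CC=O | starting material
28 | (7R,9R)-C7 3-methylbutanoate C9 alcohol | O[C@@H]1C[C@@H](OC(=O)CC(C)C)C(C)(C)[C@@H]2[C@H]3C(=O)C=C(C)[C@@H]2[C@]31C | intermediate
29 | tiglic acid ((E)-2-methylbut-2-enoic acid) | C/C=C(\C)C(=O)O | starting material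
30 | (E)-2-methylbut-2-enoic 2,4,6-trichlorobenzoic anhydride | C/C=C(\C)C(=O)OC(=O)c1c(Cl)cc(Cl)cc1Cl | intermediate
31 | CNP0194415.1 (C9 tiglate, C7 isovalerate, C1 enone) | C/C=C(\C)C(=O)O[C@@H]1C[C@@H](OC(=O)CC(C)C)C(C)(C)[C@@H]2[C@H]3C(=O)C=C(C)[C@@H]2[C@]31C | target

**Step count and risks**

Total steps: 16. Longest linear sequence: 16 (1 to 31).

Step 14. The chiral copper–boryl species may discriminate poorly between the two faces of a cycloheptenone flanked by two quaternary carbons, or the ring C enone may be borylated slowly in competition. The fallback sets out from 24 and comes back at 26, replacing catalyst control by separation and recycling. Borylation of 24 with an achiral catalyst (CuCl, NaOtBu, Xantphos, B2pin2, MeOH) would give 25 together with the C7-epimeric boronate F1. Perborate oxidation would then give 26 and the C7-epimeric ketol F2, which are diastereomers and are separated by chromatography. F2 is converted with MsCl and Et3N into the mesylate F3, which eliminates with DBU back to 24 for another pass.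

Step 9. Ring closure may be slow because both alkenes are neopentyl-like and the ring can form only from the all-axial cyclobutane conformer, so cross-metathesis dimerisation or catalyst decay may win. The fallback sets out from 12 and comes back at 19, closing ring B before the ring contraction. On the cyclopentanone the two vinyl arms sit cis-1,3 and no strained conformer is needed. Ring-closing metathesis of 12 with the same catalyst would give the bicyclo[4.2.1]nonenone F4. Diazo transfer as in step 6 would lead through the trifluoroacetyl ketone F5 to the bicyclic diazo ketone F6. Photolysis in methanol and methoxide equilibration as in step 7 would lead through the bicyclic ketene F7 and the C11-epimeric bicyclic ester F8 to the bicyclic methyl ester F9. Wolff contraction of bridged diazo ketones is known chemistry. Amidation of F9 as in step 8 returns 19.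

Step 1. The Lewis acid may strip the silyloxy group before addition, the allylsilane may react through its unsubstituted terminus, or conversion may stall in forming a quaternary carbon next to a substituted center. The fallback sets out from 1 and comes back at 4, bringing C6 in as an aldehyde enolate equivalent. Mukaiyama–Michael addition of commercial 2-methyl-1-(trimethylsilyloxy)prop-1-ene to 1 with catalytic Ph3C·SbCl6 (CH2Cl2, −78 °C) would give the silyl enol ether adduct F10, again anti to the silyloxy group. Mild aqueous acid would give the silyloxy keto aldehyde F11, and DBU the enone aldehyde F12. Wittig methylenation with Ph3P=CH2 at −78 °C, where the aldehyde should react before the enone, would then give 4.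

**Further compounds**

F1 | step 14 | C7-epimeric pinacol boronate (boron on the side of C11) | O=C1C[C@H](B2OC(C)(C)C(C)(C)O2)C(C)(C)[C@@H]3[C@H]4C(=O)C=C(C)[C@@H]3[C@]41C
F2 | step 14 | C7-epimeric ketol | O=C1C[C@H](O)C(C)(C)[C@@H]2[C@H]3C(=O)C=C(C)[C@@H]2[C@]31C
F3 | step 14 | methanesulfonate of F2 | O=C1C[C@H](OS(C)(=O)=O)C(C)(C)[C@@H]2[C@H]3C(=O)C=C(C)[C@@H]2[C@]31C
F4 | step 9 | bicyclo[4.2.1]nonenone (ring B closed on cyclopentanone 12) | O=C1C[C@@H]2[C@H](C(C)=C)[C@@]1(C)C(O[Si](C)(C)C(C)(C)C)C=CC2(C)C
F5 | step 9 | trifluoroacetyl ketone of F4 (at C11) | O=C1C(C(=O)C(F)(F)F)[C@@H]2[C@H](C(C)=C)[C@@]1(C)C(O[Si](C)(C)C(C)(C)C)C=CC2(C)C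
F6 | step 9 | bicyclic diazo ketone | O=C1C(=[N+]=[N-])[C@@H]2[C@H](C(C)=C)[C@@]1(C)C(O[Si](C)(C)C(C)(C)C)C=CC2(C)C
F7 | step 9 | bicyclic ketene | O=C=C1[C@@H]2[C@H](C(C)=C)[C@@]1(C)C(O[Si](C)(C)C(C)(C)C)C=CC2(C)C
F8 | step 9 | C11-epimeric bicyclic methyl ester | COC(=O)[C@H]1[C@@H]2[C@H](C(C)=C)[C@@]1(C)C(O[Si](C)(C)C(C)(C)C)C=CC2(C)C
F9 | step 9 | bicyclic methyl ester (rings A/B, ester anti to the bridge) | COC(=O)[C@@H]1[C@@H]2[C@H](C(C)=C)[C@@]1(C)C(O[Si](C)(C)C(C)(C)C)C=CC2(C)C
F10 | step 1 | silyl enol ether Michael adduct (aldehyde arm on C5) | C[Si](C)(C)OC1=C[C@@H](C(C)(C)C=O)[C@H](O[Si](C)(C)C(C)(C)C)C1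
F11 | step 1 | 2-[(1S,2R)-2-(tert-butyldimethylsilyloxy)-4-oxocyclopentyl]-2-methylpropanal | O=C1C[C@@H](C(C)(C)C=O)[C@H](O[Si](C)(C)C(C)(C)C)C1
F12 | step 1 | 2-methyl-2-[(1R)-4-oxocyclopent-2-en-1-yl]propanal | O=C1C=C[C@H](C(C)(C)C=O)C1
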